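**Retrosynthetic overview**
1. Target 28 ⇐ desilylation of 27 ⇐ C1'–CH2 bond from hydrindanylmethyl-lithium 25 (from iodide 17) and ring A ketone 24 (equatorial attack), alkoxide acetylated in the same flask.
2. Equatorial C4–Br of 17 ⇐ hydrogen-atom-transfer hydrogenation of vinyl bromide 13 ⇐ ketone 12.
3. Five-membered ring, quaternary C3a, C1 and the CH2Br handle of 12 ⇐ visible-light bromine-atom-transfer [3+2] annulation of bromo keto ester 11 with ethylene (second ring).
4. Cyclohexanone 9 ⇐ Pd-catalysed allylic alkylation of acyclic β-keto ester 8 (first ring) ⇐ (R)-linalool, whose carbinol carbon becomes C7, by silylation, selective ozonolysis, Roskamp homologation and cross-metathesis.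
5. Ring A ketone 24 ⇐ bromonium cyclisation and decarboxylation of prenylated tert-butyl acetoacetate 21 (made separately, joined last).

Assumption: commercial (R)-(−)-linalool is the only source of chirality. Ketone 24 is made and used as the racemate, so step 13 also forms the diastereomer of 27 with mirror-image ring A (about 1:1), which is removed by chromatography.

**Step 1**
Reactants: 1 (R)-(−)-linalool
Product: 2 triethyl{[(3R)-3,7-dimethylocta-1,6-dien-3-yl]oxy}silane
Conditions: Et3SiOTf, 2,6-lutidine, CH2Cl2, −78 → 0 °C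
Reagents that add atoms: triethylsilyl trifluoromethanesulfonate, CC[Si](CC)(CC)OS(=O)(=O)C(F)(F)F
Why: Silyl triflate silylation of the tertiary allylic alcohol masks the hydroxyl (which would otherwise close onto the later β-keto ester as a cyclic enol ether) without touching the bought stereocentre.

**Step 2**
Reactants: 2 linalool triethylsilyl ether
Product: 4 (4R)-4-methyl-4-[(triethylsilyl)oxy]hex-5-enal, via ozonide 3 (not isolated)
Conditions: O3 (1.0 equiv, Sudan Red 7B end point), CH2Cl2, −78 °C; then PPh3, −78 → 23 °C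
Reagents that add atoms: ozone, [O-][O+]=O
Why: Chemoselective ozonolysis, because the electron-rich trisubstituted alkene reacts far faster than the hindered monosubstituted vinyl group, and reductive work-up gives the aldehyde.

**Step 3**
Reactants: 4 silyloxy aldehyde; 5 methyl diazoacetate
Product: 6 methyl (6R)-6-methyl-3-oxo-6-[(triethylsilyl)oxy]oct-7-enoate
Conditions: SnCl2 (10 mol%), CH2Cl2, 23 °C
Reagents that add atoms: none
Why: Roskamp homologation (Lewis-acid-promoted addition of the diazo ester to the aldehyde, 1,2-hydride shift, loss of N2) gives the β-keto ester under conditions that leave the silyl ether and vinyl group alone.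

**Step 4**
Reactants: 6 β-keto ester; 7 (Z)-but-2-ene-1,4-diyl diacetate
Product: 8 methyl (6R,7E)-9-acetoxy-6-methyl-3-oxo-6-[(triethylsilyl)oxy]non-7-enoate
Conditions: second-generation Hoveyda–Grubbs catalyst RuCl2(H2IMes)(=CH-C6H4-2-O-i-Pr) (5 mol%), 7 (3 equiv), CH2Cl2, 40 °C
Reagents that add atoms: none
Why: Olefin cross-metathesis of the hindered vinyl group with an excess of the reactive symmetrical partner gives the E allylic acetate needed for palladium ionisation.

**Step 5**
Reactants: 8 allylic acetate β-keto ester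
Product: 9 methyl (1S,2S,3R)-2-ethenyl-3-methyl-6-oxo-3-[(triethylsilyl)oxy]cyclohexane-1-carboxylate
Conditions: Pd(PPh3)4 (5 mol%), DBU, THF, 50 °C
Reagents that add atoms: none
Why: Tsuji–Trost intramolecular allylic alkylation, in which the soft β-keto ester enolate attacks the internal allyl terminus (six- not eight-membered ring) through a chair with the C3 methyl equatorial and the silyloxy group axial, so C2 forms with vinyl cis to oxygen (about 4:1 expected, minor isomer removed) and C1 equilibrates to the trans ester.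

**Step 6**
Reactants: 9 vinyl cyclohexanone keto ester; 10 ethylene
Product: 12 methyl (1R,3aR,7R,7aS)-1-(bromomethyl)-7-methyl-4-oxo-7-[(triethylsilyl)oxy]octahydro-3aH-indene-3a-carboxylate, via bromo keto ester 11 (not isolated)
Conditions: NBS, Mg(ClO4)2 (10 mol%), EtOAc, 0 °C; then Mn2(CO)10 (5 mol%), C2H4 (3 atm), PhCF3 (0.01 M), blue LEDs (450 nm), 25 °C
Reagents that add atoms: N-bromosuccinimide, O=C1CCC(=O)N1Br
Why: Proposed new method: visible-light bromine-atom-transfer [3+2] annulation with ethylene, in which •Mn(CO)5 from photolysed Mn2(CO)10 abstracts Br from 11, the tertiary 1,3-dicarbonyl radical adds to ethylene anti to the neighbouring vinyl group (sets C3a, ester cis to the C7 oxygen), the primary radical closes 5-exo-trig onto the vinyl group through a chair-like transition state (sets C1 with CH2 trans to C7, trans ring fusion) and the new primary radical carries the chain by taking Br from 11; the closest known reaction type is Curran's iodine-atom-transfer annulation of allyl iodomalonates with alkenes and the photochemical Kharasch addition of bromomalonates.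

**Step 7**
Reactants: 12 bromomethyl hydrindanone ester
Product: 13 methyl (1R,3aS,7R,7aS)-4-bromo-1-(bromomethyl)-7-methyl-7-[(triethylsilyl)oxy]-1,2,3,6,7,7a-hexahydro-3aH-indene-3a-carboxylate
Conditions: (PhO)3P, Br2, Et3N, CH2Cl2, −60 → 40 °C
Reagents that add atoms: bromine, BrBr
Why: Ketone-to-vinyl-bromide conversion with the triphenyl phosphite–bromine reagent (Prati), regiodefined because only C5 carries α-hydrogens, with amine buffering to spare the hindered tertiary silyl ether.

**Step 8**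
Reactants: 13 vinyl bromide
Product: 14 methyl (1R,3aS,4S,7R,7aS)-4-bromo-1-(bromomethyl)-7-methyl-7-[(triethylsilyl)oxy]octahydro-3aH-indene-3a-carboxylate
Conditions: Mn(dpm)3 (10 mol%; dpm = dipivaloylmethanate), PhSiH3, t-BuOOH, i-PrOH, 23 °C
Reagents that add atoms: none
Why: Metal-hydride hydrogen-atom-transfer hydrogenation (Mukaiyama/Shenvi type) puts H on C5 and the α-bromo C4 radical then takes hydrogen axially on the face away from the axial 3a-ester, leaving bromine equatorial (4S) with both C–Br bonds intact.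

**Step 9**
Reactants: 14 dibromo ester
Product: 16 (1R,3aS,4S,7R,7aS)-4-bromo-1-(bromomethyl)-7-methyl-7-[(triethylsilyl)oxy]-3a-{[(triethylsilyl)oxy]methyl}octahydro-1H-indene, via alcohol 15 (not isolated)
Conditions: i-Bu2AlH, CH2Cl2, −78 → 0 °C; then Et3SiCl, imidazole, DMAP, CH2Cl2, 23 °C
Reagents that add atoms: chlorotriethylsilane, CC[Si](Cl)(CC)CC
Why: Hydride reduction of the ester to the neopentyl alcohol (alkyl bromides are inert to i-Bu2AlH at low temperature) followed by silylation, so that no acidic or electrophilic group remains for the organolithium step.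

**Step 10**
Reactants: 16 bis-silyl dibromide
Product: 17 (1R,3aS,4S,7R,7aS)-4-bromo-1-(iodomethyl)-7-methyl-7-[(triethylsilyl)oxy]-3a-{[(triethylsilyl)oxy]methyl}octahydro-1H-indene
Conditions: NaI, acetone, 56 °C
Reagents that add atoms: sodium iodide, [Na+].[I-]
Why: Finkelstein exchange (SN2) occurs only at the primary bromide, the neopentyl-type secondary C4 bromide being inert, and gives the iodide needed for clean halogen–lithium exchange.

**Step 11**
Reactants: 18 tert-butyl acetoacetate; 19 prenyl bromide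
Product: 21 tert-butyl 7-methyl-3-oxooct-6-enoate, via dianion 20 (not isolated)
Conditions: NaH, THF, 0 °C; n-BuLi, 0 °C; then 19, 0 → 23 °C
Reagents that add atoms: none
Why: Weiler dianion alkylation, in which the more reactive terminal carbanion of the acetoacetate dianion displaces the allylic bromide.

**Step 12**
Reactants: 21 prenylated β-keto ester
Product: 24 4-bromo-3,3-dimethylcyclohexan-1-one (racemate), via bromo ester 22 (not isolated), via keto acid 23 (not isolated)
Conditions: Et2SBr·SbCl5Br (BDSB), MeNO2, −25 °C; then CF3CO2H, CH2Cl2, 23 °C; then toluene, 80 °C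
Reagents that add atoms: bromodiethylsulfonium bromopentachloroantimonate, CC[S+](Br)CC.Br[Sb-](Cl)(Cl)(Cl)(Cl)Cl
Why: Bromonium-induced cation–olefin cyclisation through the enol carbon in a chair transition state places bromine equatorial next to the new gem-dimethyl carbon (racemic), and acidolysis of the tert-butyl ester with decarboxylation of the β-keto acid gives the ketone.

**Step 13**
Reactants: 17 iodide; 24 ring A bromoketone (racemate)
Product: 27 (1S,4S)-4-bromo-1-{[(1S,3aS,4S,7R,7aS)-4-bromo-7-methyl-7-[(triethylsilyl)oxy]-3a-{[(triethylsilyl)oxy]methyl}octahydro-1H-inden-1-yl]methyl}-3,3-dimethylcyclohexyl acetate, via alkyllithium 25 (not isolated), via lithium alkoxide 26 (not isolated)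
Conditions: t-BuLi (2.1 equiv), Et2O–pentane, −78 °C; then 24 (2.2 equiv) premixed with LaCl3·2LiCl, THF, −78 °C; then Ac2O, DMAP, −78 → 23 °C
Reagents that add atoms: acetic anhydride, CC(=O)OC(C)=O
Why: Iodine–lithium exchange at the primary iodide outruns reaction at the hindered secondary bromide, 1,2-addition to the Lewis-acid-activated ketone comes from the equatorial direction because the axial C3' methyl blocks the axial path (oxygen axial and cis to the equatorial bromine, so C4' sets C1'), the alkoxide is acetylated in situ, and the diastereomer from the other enantiomer of 24 is separated.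

**Step 14**
Reactants: 27 bis-silyl acetate
Product: 28 (1S,4S)-4-bromo-1-{[(1S,3aS,4S,7R,7aS)-4-bromo-7-hydroxy-3a-(hydroxymethyl)-7-methyloctahydro-1H-inden-1-yl]methyl}-3,3-dimethylcyclohexyl acetate (CNP0182818.1)
Conditions: HF·pyridine, pyridine, THF, 0 → 23 °C
Reagents that add atoms: none
Why: Fluoride-mediated desilylation frees the primary and tertiary alcohols while the hindered tertiary acetate and the two secondary bromides are untouched.

**Compound list**
1 | (R)-(−)-linalool, (3R)-3,7-dimethylocta-1,6-dien-3-ol | C=C[C@](C)(O)CCC=C(C)C | starting material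
2 | triethyl{[(3R)-3,7-dimethylocta-1,6-dien-3-yl]oxy}silane | C=C[C@](C)(O[Si](CC)(CC)CC)CCC=C(C)C | intermediate
3 | 3,3-dimethyl-5-{(3R)-3-methyl-3-[(triethylsilyl)oxy]pent-4-en-1-yl}-1,2,4-trioxolane (ozonide, C5 epimers) | C=C[C@](C)(O[Si](CC)(CC)CC)CCC1OOC(C)(C)O1 | intermediate
4 | (4R)-4-methyl-4-[(triethylsilyl)oxy]hex-5-enal | C=C[C@](C)(O[Si](CC)(CC)CC)CCC=O | intermediate
5 | methyl diazoacetate | COC(=O)C=[N+]=[N-] | starting material
6 | methyl (6R)-6-methyl-3-oxo-6-[(triethylsilyl)oxy]oct-7-enoate | C=C[C@](C)(O[Si](CC)(CC)CC)CCC(=O)CC(=O)OC | intermediate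
7 | (Z)-but-2-ene-1,4-diyl diacetate | CC(=O)OC/C=C\COC(C)=O | starting material
8 | methyl (6R,7E)-9-acetoxy-6-methyl-3-oxo-6-[(triethylsilyl)oxy]non-7-enoate | CC(=O)OC/C=C/[C@](C)(O[Si](CC)(CC)CC)CCC(=O)CC(=O)OC | intermediate
9 | methyl (1S,2S,3R)-2-ethenyl-3-methyl-6-oxo-3-[(triethylsilyl)oxy]cyclohexane-1-carboxylate | O=C1CC[C@@](C)(O[Si](CC)(CC)CC)[C@@H](C=C)[C@@H]1C(=O)OC | intermediate
10 | ethylene | C=C | starting material
11 | methyl (2R,3R)-1-bromo-2-ethenyl-3-methyl-6-oxo-3-[(triethylsilyl)oxy]cyclohexane-1-carboxylate (C1 epimers) | O=C1CC[C@@](C)(O[Si](CC)(CC)CC)[C@@H](C=C)C1(Br)C(=O)OC | intermediate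
12 | methyl (1R,3aR,7R,7aS)-1-(bromomethyl)-7-methyl-4-oxo-7-[(triethylsilyl)oxy]octahydro-3aH-indene-3a-carboxylate | BrC[C@@H]1CC[C@]2(C(=O)OC)C(=O)CC[C@@](C)(O[Si](CC)(CC)CC)[C@@H]12 | intermediate
13 | methyl (1R,3aS,7R,7aS)-4-bromo-1-(bromomethyl)-7-methyl-7-[(triethylsilyl)oxy]-1,2,3,6,7,7a-hexahydro-3aH-indene-3a-carboxylate | BrC[C@@H]1CC[C@]2(C(=O)OC)C(Br)=CC[C@@](C)(O[Si](CC)(CC)CC)[C@@H]12 | intermediate
14 | methyl (1R,3aS,4S,7R,7aS)-4-bromo-1-(bromomethyl)-7-methyl-7-[(triethylsilyl)oxy]octahydro-3aH-indene-3a-carboxylate | BrC[C@@H]1CC[C@]2(C(=O)OC)[C@@H](Br)CC[C@@](C)(O[Si](CC)(CC)CC)[C@@H]12 | intermediate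
15 | [(1R,3aS,4S,7R,7aS)-4-bromo-1-(bromomethyl)-7-methyl-7-[(triethylsilyl)oxy]octahydro-3aH-inden-3a-yl]methanol | BrC[C@@H]1CC[C@]2(CO)[C@@H](Br)CC[C@@](C)(O[Si](CC)(CC)CC)[C@@H]12 | intermediate
16 | (1R,3aS,4S,7R,7aS)-4-bromo-1-(bromomethyl)-7-methyl-7-[(triethylsilyl)oxy]-3a-{[(triethylsilyl)oxy]methyl}octahydro-1H-indene | BrC[C@@H]1CC[C@]2(CO[Si](CC)(CC)CC)[C@@H](Br)CC[C@@](C)(O[Si](CC)(CC)CC)[C@@H]12 | intermediate
17 | (1R,3aS,4S,7R,7aS)-4-bromo-1-(iodomethyl)-7-methyl-7-[(triethylsilyl)oxy]-3a-{[(triethylsilyl)oxy]methyl}octahydro-1H-indene | IC[C@@H]1CC[C@]2(CO[Si](CC)(CC)CC)[C@@H](Br)CC[C@@](C)(O[Si](CC)(CC)CC)[C@@H]12 | intermediate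
18 | tert-butyl acetoacetate (tert-butyl 3-oxobutanoate) | CC(=O)CC(=O)OC(C)(C)C | starting material
19 | prenyl bromide (1-bromo-3-methylbut-2-ene) | CC(C)=CCBr | starting material
20 | sodium lithium dianion of tert-butyl 3-oxobutanoate | [Na+].[Li+].[CH2-]C(=O)[CH-]C(=O)OC(C)(C)C | intermediate
21 | tert-butyl 7-methyl-3-oxooct-6-enoate | CC(C)=CCCC(=O)CC(=O)OC(C)(C)C | intermediate
22 | tert-butyl 3-bromo-2,2-dimethyl-6-oxocyclohexane-1-carboxylate (racemate; 3S enantiomer drawn, C1 epimers) | O=C1CC[C@H](Br)C(C)(C)C1C(=O)OC(C)(C)C | intermediate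
23 | 3-bromo-2,2-dimethyl-6-oxocyclohexane-1-carboxylic acid (racemate; 3S enantiomer drawn) | O=C1CC[C@H](Br)C(C)(C)C1C(=O)O | intermediate
24 | 4-bromo-3,3-dimethylcyclohexan-1-one (racemate; the 4S enantiomer drawn is the one carried into 27) | O=C1CC[C@H](Br)C(C)(C)C1 | intermediate
25 | {[(1R,3aS,4S,7R,7aS)-4-bromo-7-methyl-7-[(triethylsilyl)oxy]-3a-{[(triethylsilyl)oxy]methyl}octahydro-1H-inden-1-yl]methyl}lithium | [Li]C[C@@H]1CC[C@]2(CO[Si](CC)(CC)CC)[C@@H](Br)CC[C@@](C)(O[Si](CC)(CC)CC)[C@@H]12 | intermediate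
26 | lithium (1S,4S)-4-bromo-1-{[(1S,3aS,4S,7R,7aS)-4-bromo-7-methyl-7-[(triethylsilyl)oxy]-3a-{[(triethylsilyl)oxy]methyl}octahydro-1H-inden-1-yl]methyl}-3,3-dimethylcyclohexan-1-olate | [Li]O[C@]1(C[C@@H]2CC[C@]3(CO[Si](CC)(CC)CC)[C@@H](Br)CC[C@@](C)(O[Si](CC)(CC)CC)[C@@H]23)CC[C@H](Br)C(C)(C)C1 | intermediate
27 | (1S,4S)-4-bromo-1-{[(1S,3aS,4S,7R,7aS)-4-bromo-7-methyl-7-[(triethylsilyl)oxy]-3a-{[(triethylsilyl)oxy]methyl}octahydro-1H-inden-1-yl]methyl}-3,3-dimethylcyclohexyl acetate | CC(=O)O[C@]1(C[C@@H]2CC[C@]3(CO[Si](CC)(CC)CC)[C@@H](Br)CC[C@@](C)(O[Si](CC)(CC)CC)[C@@H]23)CC[C@H](Br)C(C)(C)C1 | intermediate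
28 | (1S,4S)-4-bromo-1-{[(1S,3aS,4S,7R,7aS)-4-bromo-7-hydroxy-3a-(hydroxymethyl)-7-methyloctahydro-1H-inden-1-yl]methyl}-3,3-dimethylcyclohexyl acetate (CNP0182818.1) | CC(=O)O[C@]1(C[C@@H]2CC[C@]3(CO)[C@@H](Br)CC[C@@](C)(O)[C@@H]23)CC[C@H](Br)C(C)(C)C1 | target

**Step count and weak points**
Total step count: 14. Longest linear sequence: 12 (steps 1–10, 13, 14); steps 11–12 make the ring A ketone.

Step 5 (allylic alkylation next to the fully substituted C3; risk of eight-membered ring formation or a poor cis:trans ratio at C2/C3). The fallback sets out from 6 and comes back at 9, replacing steps 4 and 5. Ozonolysis of the remaining vinyl group of 6 (O3, CH2Cl2, −78 °C; PPh3) gives methyl (6R)-6-methyl-3,7-dioxo-6-[(triethylsilyl)oxy]heptanoate F1. Piperidinium acetate closes it by intramolecular Knoevenagel condensation to methyl (3R)-3-methyl-6-oxo-3-[(triethylsilyl)oxy]cyclohex-1-ene-1-carboxylate F2. HF·pyridine gives methyl (3R)-3-hydroxy-3-methyl-6-oxocyclohex-1-ene-1-carboxylate F3. CH2=CHMgBr (2.5 equiv, THF, −78 °C) then adds 1,4 on the face of the magnesium alkoxide (hydroxyl-directed conjugate addition) to give methyl (1S,2S,3R)-2-ethenyl-3-hydroxy-3-methyl-6-oxocyclohexane-1-carboxylate F4, and Et3SiOTf/2,6-lutidine returns 9.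

Step 6 (the proposed annulation; premature bromine transfer before ring closure, telomerisation with ethylene, or the cis-fused isomer could intervene). The fallback sets out from 9 and comes back at 12 using known chemistry. C-alkylation of 9 with BrCH2CH2Cl (K2CO3, DMF), anti to the vinyl group, gives methyl (1R,2S,3R)-1-(2-chloroethyl)-2-ethenyl-3-methyl-6-oxo-3-[(triethylsilyl)oxy]cyclohexane-1-carboxylate F5. NaI in acetone gives methyl (1R,2S,3R)-2-ethenyl-1-(2-iodoethyl)-3-methyl-6-oxo-3-[(triethylsilyl)oxy]cyclohexane-1-carboxylate F6. Curran iodine-atom-transfer 5-exo cyclisation ((Bu3Sn)2 10 mol%, sunlamp, benzene, 80 °C) gives methyl (1R,3aR,7R,7aS)-1-(iodomethyl)-7-methyl-4-oxo-7-[(triethylsilyl)oxy]octahydro-3aH-indene-3a-carboxylate F7, and halide exchange with excess n-Bu4NBr in acetone at 56 °C gives 12.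

Step 13 (the organolithium must form in the presence of the secondary C4 bromide, a hindered tertiary alkoxide must be acetylated in situ, and the racemic ketone caps the yield of the wanted diastereomer near one half). The fallback sets out from 17 and 24 and comes back at 27. A samarium Barbier coupling (SmI2 2.5 equiv, HMPA, THF, 23 °C, minutes) reduces only the primary iodide and gives, after separation from its ring A diastereomer, (1S,4S)-4-bromo-1-{[(1S,3aS,4S,7R,7aS)-4-bromo-7-methyl-7-[(triethylsilyl)oxy]-3a-{[(triethylsilyl)oxy]methyl}octahydro-1H-inden-1-yl]methyl}-3,3-dimethylcyclohexan-1-ol F8. Separate acetylation (Ac2O, DMAP, Et3N, 40 °C) then gives 27.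

**Further compounds**
F1 | step 5 | methyl (6R)-6-methyl-3,7-dioxo-6-[(triethylsilyl)oxy]heptanoate | O=C[C@](C)(O[Si](CC)(CC)CC)CCC(=O)CC(=O)OC
F2 | step 5 | methyl (3R)-3-methyl-6-oxo-3-[(triethylsilyl)oxy]cyclohex-1-ene-1-carboxylate | O=C1CC[C@@](C)(O[Si](CC)(CC)CC)C=C1C(=O)OC
F3 | step 5 | methyl (3R)-3-hydroxy-3-methyl-6-oxocyclohex-1-ene-1-carboxylate | O=C1CC[C@@](C)(O)C=C1C(=O)OC
F4 | step 5 | methyl (1S,2S,3R)-2-ethenyl-3-hydroxy-3-methyl-6-oxocyclohexane-1-carboxylate | O=C1CC[C@@](C)(O)[C@@H](C=C)[C@@H]1C(=O)OC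
F5 | step 6 | methyl (1R,2S,3R)-1-(2-chloroethyl)-2-ethenyl-3-methyl-6-oxo-3-[(triethylsilyl)oxy]cyclohexane-1-carboxylate | O=C1CC[C@@](C)(O[Si](CC)(CC)CC)[C@@H](C=C)[C@@]1(CCCl)C(=O)OC
F6 | step 6 | methyl (1R,2S,3R)-2-ethenyl-1-(2-iodoethyl)-3-methyl-6-oxo-3-[(triethylsilyl)oxy]cyclohexane-1-carboxylate | O=C1CC[C@@](C)(O[Si](CC)(CC)CC)[C@@H](C=C)[C@@]1(CCI)C(=O)OC
F7 | step 6 | methyl (1R,3aR,7R,7aS)-1-(iodomethyl)-7-methyl-4-oxo-7-[(triethylsilyl)oxy]octahydro-3aH-indene-3a-carboxylate | IC[C@@H]1CC[C@]2(C(=O)OC)C(=O)CC[C@@](C)(O[Si](CC)(CC)CC)[C@@H]12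
F8 | step 13 | (1S,4S)-4-bromo-1-{[(1S,3aS,4S,7R,7aS)-4-bromo-7-methyl-7-[(triethylsilyl)oxy]-3a-{[(triethylsilyl)oxy]methyl}octahydro-1H-inden-1-yl]methyl}-3,3-dimethylcyclohexan-1-ol | O[C@]1(C[C@@H]2CC[C@]3(CO[Si](CC)(CC)CC)[C@@H](Br)CC[C@@](C)(O[Si](CC)(CC)CC)[C@@H]23)CC[C@H](Br)C(C)(C)C1
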